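The synthesis hinges on the C4–C4a bond, made by acylating a ring A carbanion at the future C4a with C4, which is stored as the lactone carbonyl of a 4-aryloxycoumarin. The feature used is that O2′, C2′, C1′, C2, C3 and C4 close a six-membered lactone while the aryl ether oxygen already is O1. Because O1 and C4 are trans across C2=C3 in this lactone, the key step relays the acyl group through tert-butoxide, lets the enol ether equilibrate, then closes ring C by bromine–lithium exchange and frees the 2′-OH, all in one flask. The precursor is 6-allyloxy-3,7-dimethoxycoumarin bearing a 2-bromo-3,5-bis(benzyloxy)phenoxy group at C4.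

Key step: step 8

Remark on the chemistry: the persulfate oxidation is run on the free acid 1 and the ester is installed afterwards as the allyl ester, because a methyl salicylate would be saponified in the alkaline oxidation; flavone numbering is used for the atoms of rings A, B and C.

Step 1
Reactants: 1 4-methoxysalicylic acid (2-hydroxy-4-methoxybenzoic acid)
Product: 3 2,5-dihydroxy-4-methoxybenzoic acid, via 5-O-sulfate ester 2 (not isolated)
Conditions: K2S2O8, 10% aq. NaOH, 0 → 20 °C; then conc. HCl, 90 °C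
Reagents that add atoms: potassium peroxodisulfate, [K+].[K+].[O-]S(=O)(=O)OOS(=O)(=O)[O-]
Why: The Elbs persulfate oxidation attacks the phenoxide at the carbon para to the phenolic oxygen (C5, also ortho to the methoxy group), and the aryl sulfate is then hydrolysed in acid.

Step 2
Reactants: 3 2,5-dihydroxy-4-methoxybenzoic acid
Product: 4 allyl 5-(allyloxy)-2-hydroxy-4-methoxybenzoate
Conditions: allyl bromide (2.1 equiv), K2CO3 (2.2 equiv), DMF, 25 → 40 °C
Reagents that add atoms: allyl bromide, C=CCBr
Why: Williamson-type O-alkylation should allylate the carboxylate and the free 5-OH, while the 2-OH stays tied up in its hydrogen bond to the ester carbonyl and is spared at two equivalents of allyl bromide.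

Step 3
Reactants: 4 allyl 5-(allyloxy)-2-hydroxy-4-methoxybenzoate; 5 methoxyacetyl chloride
Product: 6 allyl 5-(allyloxy)-4-methoxy-2-[(methoxyacetyl)oxy]benzoate
Conditions: Et3N, DMAP (cat.), CH2Cl2, 0 °C → rt
Reagents that add atoms: none
Why: DMAP-catalysed O-acylation of the chelated phenol by the acid chloride should give the aryl methoxyacetate that carries the future C3 with its methoxy group.

Step 4
Reactants: 6 allyl 5-(allyloxy)-4-methoxy-2-[(methoxyacetyl)oxy]benzoate
Product: 7 6-(allyloxy)-4-hydroxy-3,7-dimethoxy-2H-chromen-2-one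
Conditions: LiN(SiMe3)2 (2.2 equiv), THF, −78 → 0 °C; then 1 M HCl
Reagents that add atoms: none
Why: In this Dieckmann-type (intramolecular Claisen) condensation the enolate of the aryl methoxyacetate attacks the neighbouring allyl ester in a six-membered closure, allyl oxide leaves, and deprotonation of the acidic chromane-2,4-dione to the coumarin-4-olate should make the closure irreversible.

Step 5
Reactants: 7 6-(allyloxy)-4-hydroxy-3,7-dimethoxy-2H-chromen-2-one
Product: 8 6-(allyloxy)-3,7-dimethoxy-2-oxo-2H-chromen-4-yl 4-methylbenzenesulfonate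
Conditions: TsCl, Et3N, CH2Cl2, 0 °C → rt
Reagents that add atoms: p-toluenesulfonyl chloride, Cc1ccc(cc1)S(=O)(=O)Cl
Why: O-sulfonylation of the vinylogous acid turns the 4-oxygen into the leaving group of a vinylogous mixed anhydride, and the tosylate is isolated so that no sulfonyl chloride meets the phenol of step 7.

Step 6
Reactants: 9 3,5-bis(benzyloxy)phenol
Product: 10 3,5-bis(benzyloxy)-2-bromophenol
Conditions: NBS (1.0 equiv), i-Pr2NH (10 mol%), CH2Cl2, −78 → 0 °C
Reagents that add atoms: N-bromosuccinimide, O=C1CCC(=O)N1Br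
Why: In this amine-catalysed ortho-bromination of a phenol the N-bromoamine formed from NBS is delivered through a hydrogen bond to the carbon next to the hydroxyl, which is also para to a benzyloxy group, and one equivalent at low temperature should limit dibromination.

Step 7
Reactants: 8 6-(allyloxy)-3,7-dimethoxy-2-oxo-2H-chromen-4-yl 4-methylbenzenesulfonate; 10 3,5-bis(benzyloxy)-2-bromophenol
Product: 11 6-(allyloxy)-4-[3,5-bis(benzyloxy)-2-bromophenoxy]-3,7-dimethoxy-2H-chromen-2-one
Conditions: Cs2CO3, DMF, 50 °C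
Reagents that add atoms: none
Why: Addition–elimination (nucleophilic vinylic substitution) of the cesium phenoxide at C4 of the 4-tosyloxycoumarin should form the aryl enol ether that becomes O1–C2 of the flavone.

Step 8
Reactants: 11 6-(allyloxy)-4-[3,5-bis(benzyloxy)-2-bromophenoxy]-3,7-dimethoxy-2H-chromen-2-one
Product: 15 2-[5-(allyloxy)-2-hydroxy-4-methoxyphenyl]-5,7-bis(benzyloxy)-3-methoxy-4H-chromen-4-one, via ring-opened (Z)-tert-butyl ester phenoxide 12 (not isolated), via ring-opened (E)-tert-butyl ester phenoxide 13 (not isolated), via (E)-aryllithium 14 (not isolated)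
Conditions: KOt-Bu (1.0 equiv), THF, 0 → 45 °C; then t-BuLi (2.05 equiv), −100 → −20 °C; aq. NH4Cl
Reagents that add atoms: none
Why: Proposed new method: in 11 the aryl ether oxygen (future O1) and the lactone carbonyl (future C4) are held trans across the enol ether double bond, so a ring A carbanion cannot reach the carbonyl while the lactone is closed, and the acyl group is therefore relayed through tert-butoxide. KOt-Bu opens the aryl lactone by transesterification to the (Z)-ester phenoxide 12, whose push–pull double bond can rotate through an ortho-quinone-methide/ester-enolate form to the (E)-isomer 13, in which the bulky ester lies next to the aryloxy group. Bromine–lithium exchange with t-BuLi at −100 °C, which should outrun addition to the hindered and anionic tert-butyl ester, gives aryllithium 14; it attacks the ester carbonyl in a 6-exo-trig closure, tert-butoxide leaves, and C4–C4a and the pyranone ring are formed with the 2′-phenoxide already free. The closest known reactions are Parham cyclisations of aryllithiums onto esters, the alkoxide opening of coumarins to coumarinate esters and the base-induced coumarinate-to-coumarate isomerisation. No stereocentre is formed; the bromine fixes which ortho carbon becomes C4a, and attack on the ether-bearing carbon would need a four-membered transition state. The step needs E/Z equilibration before lithiation and exchange faster than addition, which the 2′-phenoxide donor, the bulk of the tert-butyl ester, the low temperature and the exact stoichiometry of t-BuLi are meant to secure.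

Step 9
Reactants: 15 2-[5-(allyloxy)-2-hydroxy-4-methoxyphenyl]-5,7-bis(benzyloxy)-3-methoxy-4H-chromen-4-one
Product: 16 2-[5-(allyloxy)-2-(benzyloxy)-4-methoxyphenyl]-5,7-bis(benzyloxy)-3-methoxy-4H-chromen-4-one
Conditions: BnBr, K2CO3, DMF, rt
Reagents that add atoms: benzyl bromide, BrCc1ccccc1
Why: Williamson etherification of the only free phenol should give the 2′-benzyl ether, which leaves with the other benzyl groups in the last step.

Step 10
Reactants: 16 2-[5-(allyloxy)-2-(benzyloxy)-4-methoxyphenyl]-5,7-bis(benzyloxy)-3-methoxy-4H-chromen-4-one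
Product: 17 5,7-bis(benzyloxy)-2-[2-(benzyloxy)-5-hydroxy-4-methoxyphenyl]-3-methoxy-4H-chromen-4-one
Conditions: Pd(PPh3)4 (5 mol%), morpholine (5 equiv), THF, rt
Reagents that add atoms: none
Why: In this Tsuji–Trost-type deallylation zerovalent palladium ionises the allyl aryl ether to a π-allyl complex and the phenoxide, and morpholine captures the allyl group, which should leave the benzyl ethers and the pyranone untouched.

Step 11
Reactants: 17 5,7-bis(benzyloxy)-2-[2-(benzyloxy)-5-hydroxy-4-methoxyphenyl]-3-methoxy-4H-chromen-4-one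
Product: 18 4-(benzyloxy)-5-[5,7-bis(benzyloxy)-3-methoxy-4-oxo-4H-chromen-2-yl]-2-methoxyphenyl acetate
Conditions: Ac2O, pyridine, DMAP (cat.), CH2Cl2, rt
Reagents that add atoms: acetic anhydride, CC(=O)OC(C)=O
Why: Acylation of the single free phenol should place the acetate on the 5′-oxygen only.

Step 12
Reactants: 18 4-(benzyloxy)-5-[5,7-bis(benzyloxy)-3-methoxy-4-oxo-4H-chromen-2-yl]-2-methoxyphenyl acetate
Product: 19 5,7,2′,5′-tetrahydroxy-3,4′-dimethoxyflavone 5′-acetate
Conditions: H2 (1 atm), palladium on carbon (10% Pd/C), EtOAc/THF, rt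
Reagents that add atoms: none
Why: Hydrogenolysis should cleave the three benzyl aryl ethers, while the aryl acetate and the tetrasubstituted double bond of the pyranone survive under neutral conditions in a non-nucleophilic solvent.

Compound list

1 | 4-methoxysalicylic acid (2-hydroxy-4-methoxybenzoic acid) | COc1ccc(C(=O)O)c(O)c1 | starting material
2 | 2-hydroxy-4-methoxy-5-(sulfooxy)benzoic acid | COc1cc(O)c(C(=O)O)cc1OS(=O)(=O)O | intermediate
3 | 2,5-dihydroxy-4-methoxybenzoic acid | COc1cc(O)c(C(=O)O)cc1O | intermediate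
4 | allyl 5-(allyloxy)-2-hydroxy-4-methoxybenzoate | COc1cc(O)c(C(=O)OCC=C)cc1OCC=C | intermediate
5 | methoxyacetyl chloride | COCC(=O)Cl | starting material
6 | allyl 5-(allyloxy)-4-methoxy-2-[(methoxyacetyl)oxy]benzoate | COCC(=O)Oc1cc(OC)c(OCC=C)cc1C(=O)OCC=C | intermediate
7 | 6-(allyloxy)-4-hydroxy-3,7-dimethoxy-2H-chromen-2-one | COc1cc2oc(=O)c(OC)c(O)c2cc1OCC=C | intermediate
8 | 6-(allyloxy)-3,7-dimethoxy-2-oxo-2H-chromen-4-yl 4-methylbenzenesulfonate | COc1cc2oc(=O)c(OC)c(OS(=O)(=O)c3ccc(C)cc3)c2cc1OCC=C | intermediate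
9 | 3,5-bis(benzyloxy)phenol | Oc1cc(OCc2ccccc2)cc(OCc2ccccc2)c1 | starting material
10 | 3,5-bis(benzyloxy)-2-bromophenol | Oc1cc(OCc2ccccc2)cc(OCc2ccccc2)c1Br | intermediate
11 | 6-(allyloxy)-4-[3,5-bis(benzyloxy)-2-bromophenoxy]-3,7-dimethoxy-2H-chromen-2-one | O=c1oc2cc(OC)c(OCC=C)cc2c(Oc2cc(OCc3ccccc3)cc(OCc3ccccc3)c2Br)c1OC | intermediate
12 | tert-butyl (2Z)-3-[5-(allyloxy)-4-methoxy-2-oxidophenyl]-3-[3,5-bis(benzyloxy)-2-bromophenoxy]-2-methoxyprop-2-enoate, potassium salt | CO/C(C(=O)OC(C)(C)C)=C(\Oc1cc(OCc2ccccc2)cc(OCc2ccccc2)c1Br)c1cc(OCC=C)c(OC)cc1[O-].[K+] | intermediate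
13 | tert-butyl (2E)-3-[5-(allyloxy)-4-methoxy-2-oxidophenyl]-3-[3,5-bis(benzyloxy)-2-bromophenoxy]-2-methoxyprop-2-enoate, potassium salt | CO/C(C(=O)OC(C)(C)C)=C(/Oc1cc(OCc2ccccc2)cc(OCc2ccccc2)c1Br)c1cc(OCC=C)c(OC)cc1[O-].[K+] | intermediate
14 | tert-butyl (2E)-3-[5-(allyloxy)-4-methoxy-2-oxidophenyl]-3-[3,5-bis(benzyloxy)-2-lithiophenoxy]-2-methoxyprop-2-enoate, potassium salt | CO/C(C(=O)OC(C)(C)C)=C(/Oc1cc(OCc2ccccc2)cc(OCc2ccccc2)c1[Li])c1cc(OCC=C)c(OC)cc1[O-].[K+] | intermediate
15 | 2-[5-(allyloxy)-2-hydroxy-4-methoxyphenyl]-5,7-bis(benzyloxy)-3-methoxy-4H-chromen-4-one | COc1c(-c2cc(OCC=C)c(OC)cc2O)oc2cc(OCc3ccccc3)cc(OCc3ccccc3)c2c1=O | intermediate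
16 | 2-[5-(allyloxy)-2-(benzyloxy)-4-methoxyphenyl]-5,7-bis(benzyloxy)-3-methoxy-4H-chromen-4-one | COc1c(-c2cc(OCC=C)c(OC)cc2OCc2ccccc2)oc2cc(OCc3ccccc3)cc(OCc3ccccc3)c2c1=O | intermediate
17 | 5,7-bis(benzyloxy)-2-[2-(benzyloxy)-5-hydroxy-4-methoxyphenyl]-3-methoxy-4H-chromen-4-one | COc1c(-c2cc(O)c(OC)cc2OCc2ccccc2)oc2cc(OCc3ccccc3)cc(OCc3ccccc3)c2c1=O | intermediate
18 | 4-(benzyloxy)-5-[5,7-bis(benzyloxy)-3-methoxy-4-oxo-4H-chromen-2-yl]-2-methoxyphenyl acetate | COc1c(-c2cc(OC(C)=O)c(OC)cc2OCc2ccccc2)oc2cc(OCc3ccccc3)cc(OCc3ccccc3)c2c1=O | intermediate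
19 | 5,7,2′,5′-tetrahydroxy-3,4′-dimethoxyflavone 5′-acetate (5-(5,7-dihydroxy-3-methoxy-4-oxo-4H-chromen-2-yl)-4-hydroxy-2-methoxyphenyl acetate) | COc1cc(O)c(-c2oc3cc(O)cc(O)c3c(=O)c2OC)cc1OC(C)=O | target

Total step count: 12. Longest linear sequence: 11 steps (steps 1–5 and 7–12, from 1 to 19); step 6 is a one-step side branch from 9.

Steps most likely to fail

Step 8 (Proposed new method). The E/Z equilibration of the ring-opened ester may stay incomplete, so that part of the aryllithium cannot reach the carbonyl. The organolithium may also be diverted by addition of t-BuLi to the ester, by a 1,3-shift of the vinyl group from oxygen to carbon, or by attack on the allyl ether. The fallback is a Baker–Venkataraman sequence of known chemistry that sets out from 4 and comes back to the route at 16. Compound 4 is benzylated at the 2-OH (BnBr, K2CO3, DMF, 60 °C) to allyl 5-(allyloxy)-2-(benzyloxy)-4-methoxybenzoate F1 and saponified (LiOH, THF/H2O) to 5-(allyloxy)-2-(benzyloxy)-4-methoxybenzoic acid F2. Separately, Hoesch acylation of phloroglucinol with methoxyacetonitrile (ZnCl2, HCl, Et2O; then hot water) gives 2-methoxy-1-(2,4,6-trihydroxyphenyl)ethan-1-one F3. Its two non-chelated hydroxyls are benzylated (BnBr 2 equiv, K2CO3, DMF) to 1-[2,4-bis(benzyloxy)-6-hydroxyphenyl]-2-methoxyethan-1-one F4. Esterification of F4 with F2 (EDC·HCl, DMAP, CH2Cl2) gives 3,5-bis(benzyloxy)-2-(methoxyacetyl)phenyl 5-(allyloxy)-2-(benzyloxy)-4-methoxybenzoate F5. Base (LiN(SiMe3)2, THF, −20 °C) shifts the aroyl group to carbon to give 1-[5-(allyloxy)-2-(benzyloxy)-4-methoxyphenyl]-3-[2,4-bis(benzyloxy)-6-hydroxyphenyl]-2-methoxypropane-1,3-dione F6. Cyclodehydration (cat. p-TsOH, toluene, 70 °C) should then give 16, which continues with step 10.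

Step 7. The hindered ortho-bromophenoxide may attack sulfur and take over the sulfonyl group instead of adding to the methoxy-flanked C4, or the addition may be too slow. The fallback sets out from 7 and comes back at 11, using a leaving group that can depart only after attack at carbon. Deoxychlorination of 7 (POCl3, benzyltriethylammonium chloride, MeCN, 80 °C) gives 6-(allyloxy)-4-chloro-3,7-dimethoxy-2H-chromen-2-one F7, and displacement of chloride by 10 (K2CO3, DMF, 60 °C) should give 11.

Step 6. Bromination may lose positional control (attack para to the hydroxyl, between the two benzyloxy groups) or run on to the dibromide. The fallback sets out from 9 and comes back at 10, fixing the position by directed metalation instead of by innate reactivity. O-Carbamoylation (ClCONEt2, K2CO3, MeCN, reflux) gives 3,5-bis(benzyloxy)phenyl diethylcarbamate F8. Ortho-lithiation between the carbamate and a benzyloxy group (s-BuLi, TMEDA, THF, −78 °C), quenched with 1,2-dibromotetrachloroethane, gives 3,5-bis(benzyloxy)-2-bromophenyl diethylcarbamate F9. Hydrolysis (KOH, EtOH, reflux) should release 10.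

Further compounds

F1 | step 8 | allyl 5-(allyloxy)-2-(benzyloxy)-4-methoxybenzoate | C=CCOC(=O)c1cc(OCC=C)c(OC)cc1OCc1ccccc1
F2 | step 8 | 5-(allyloxy)-2-(benzyloxy)-4-methoxybenzoic acid | OC(=O)c1cc(OCC=C)c(OC)cc1OCc1ccccc1
F3 | step 8 | 2-methoxy-1-(2,4,6-trihydroxyphenyl)ethan-1-one | COCC(=O)c1c(O)cc(O)cc1O
F4 | step 8 | 1-[2,4-bis(benzyloxy)-6-hydroxyphenyl]-2-methoxyethan-1-one | COCC(=O)c1c(O)cc(OCc2ccccc2)cc1OCc1ccccc1
F5 | step 8 | 3,5-bis(benzyloxy)-2-(methoxyacetyl)phenyl 5-(allyloxy)-2-(benzyloxy)-4-methoxybenzoate | COCC(=O)c1c(OC(=O)c2cc(OCC=C)c(OC)cc2OCc2ccccc2)cc(OCc2ccccc2)cc1OCc1ccccc1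
F6 | step 8 | 1-[5-(allyloxy)-2-(benzyloxy)-4-methoxyphenyl]-3-[2,4-bis(benzyloxy)-6-hydroxyphenyl]-2-methoxypropane-1,3-dione (racemic) | COC(C(=O)c1cc(OCC=C)c(OC)cc1OCc1ccccc1)C(=O)c1c(O)cc(OCc2ccccc2)cc1OCc1ccccc1
F7 | step 7 | 6-(allyloxy)-4-chloro-3,7-dimethoxy-2H-chromen-2-one | COc1cc2oc(=O)c(OC)c(Cl)c2cc1OCC=C
F8 | step 6 | 3,5-bis(benzyloxy)phenyl diethylcarbamate | CCN(CC)C(=O)Oc1cc(OCc2ccccc2)cc(OCc2ccccc2)c1
F9 | step 6 | 3,5-bis(benzyloxy)-2-bromophenyl diethylcarbamate | CCN(CC)C(=O)Oc1cc(OCc2ccccc2)cc(OCc2ccccc2)c1Br
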